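## Structural features

The target is a 2,3-dihydro-1-benzofuran: a benzene ring (ring A) fused through C3a and C7a to a five-membered oxygen ring (ring B: O1, C2, C3). Ring A carries an acetyl group at C5 and a hydroxyl at C6, hydrogen-bonded to each other, with O1 para to the acetyl group. C2 carries a 3-acetoxyprop-1-en-2-yl chain and the adjacent C3 an angelate, (2Z)-2-methylbut-2-enoate. The two neighbouring stereocentres are (2R,3R), which is the 2,3-cis arrangement; C2 is S in every C3-unsubstituted intermediate only because the priorities change, not the geometry. Fragile groups are the Z-angelate (isomerized to the tiglate by nucleophilic amines or heat), the allylic acetate and above all the C3 ester. C3 sits on C3a, which is para to the C6 oxygen and ortho to the carbon bearing O1, so the C3–O bond ionizes easily and loss of the C2 proton then gives the aromatic benzofuran. The real difficulty is to place oxygen on C3, cis to the C2 chain, without aromatizing ring B, and to tell three oxygen functions apart at the end. The key step uses the same electronic feature: the para/ortho oxygen pair makes the C3–H bond a hydride donor, and a carboxyl group on the carbon that becomes the acetoxymethyl group can reach the C3 cation only on the face of the C2 chain, so a temporary cis-fused lactone (ring C) fixes C3.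

## Logic of the disconnections

16 back to 14 (through 15): the O–Si bond and the two ketal C–O bonds are cut. The free hydroxy ketone would not survive hydride reduction and would deactivate the ring for C–H oxidation, so it is carried masked. The forward step must unmask without ionizing the C3 ester, hence ketal first (acetyl restored), then buffered fluoride.

14 back to 11 and 12: the C3 O–acyl bond is cut, so that the most labile ester and the Z-alkene arrive last. The forward acylation must avoid heat, acid and nucleophilic catalysts.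

11 back to 10: the primary O–acetyl bond is cut. This leaves a diol whose two hydroxyls differ clearly in hindrance; the forward step needs primary-over-secondary selectivity.

10 back to 9: the primary carbinol carbon is raised to the acyl level and joined to the C3 oxygen. The lactone ties the C3 oxygen to the C2 chain and so encodes the cis relation; the forward step needs 1,2-selective reduction of a conjugated lactone.

9 back to 8: the C3–O bond is cut (key step). This removes one ring, one stereocentre and the benzylic oxygen, leaving an acid with a single stereocentre. The forward step demands that carboxyl capture of the C3 cation outruns loss of the C2 proton. The bulky silyl ether and the dioxolane are retained in 8 for that reason, and 8 is made immediately before use so that acid and ketal do not sit together.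

8 back to 7, and 7 back to 5 (through 6): the C–O bonds at the side-chain carbon are removed, back to a methyl group. The isopropenyl group can then come from a bulk diene; the forward allylic oxidation must choose the methyl group over the oxygen-bearing C2 methine.

5 back to 4 and 3: the ketal and the silyl ether are removed. The silyl group goes on first because the hydrogen-bonded hydroxy ketone resists ketalization.

3 back to 1 and 2: the C3–C3a bond and the O1–C2 bond are cut. Both form in one palladium-catalysed annulation, which also sets C2 by catalyst control. The forward step demands insertion at the unsubstituted vinyl end of 2 and face-selective attack of the phenoxide.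

## Other disconnections considered

Alternative 1: The cut is the O1–C2 bond, with the isopropenyl double bond traced back to a gem-dimethyl-substituted ring carbon; ring B is unfolded to the six-membered cis-chromanol ester A1 ((3R,4R)).
- Forward key step: the C3 hydroxyl of A1 would be converted to a triflate (Tf2O, 2,6-lutidine). O1 would shift from the quaternary carbon to C3 with inversion, and the tertiary cation left behind would lose a methyl proton to give A2.
- In favour: both stereocentres of A1 are of the kind that enantioselective cis-dihydroxylation sets reliably. The angelate is already in place and the acetyl group needs no ketal. On reagent-controlled stereochemistry and protecting-group count this alternative is the equal or the better of the chosen plan.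
- Against: O1 is para to the acetyl group and a poor migrating nucleophile. A triflate next to a quaternary carbon can also trigger methyl shift or elimination, and the cation can lose the wrong proton. The angelate must survive strongly electrophilic conditions, and selective acylation of the benzylic hydroxyl of a cis-diol is not trivial.
- Comparison: A2 has a plain isopropenyl group, so the methyl would have to be oxidized and acetylated at the very end beside the angelate and the ionizable C3 ester. The chosen plan does that oxidation early on a robust intermediate. Step counts are comparable; the chosen route is preferred because its uncertain step falls on a simple acid.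

Alternative 2: The cut is the C–C bond between C2 and the future central carbon of the propenyl unit.
- Forward key step: the diazo ester A3 (C3 oxygen in place, C2 an unsubstituted methylene) would be treated with Rh2(OAc)4. The rhodium carbene would insert into the C2–H bond next to O1 and give the cis-fused phosphono lactone A4. Horner–Wadsworth–Emmons reaction of A4 with formaldehyde would then give the same lactone 9.
- In favour: every step has close precedent. C3 would come from an asymmetric carbonyl reduction and C2 from the cis ring fusion. No benzylic cation is formed, so the aromatization that threatens the chosen key step cannot occur. On mechanistic security this alternative is the better plan, and from 9 onward the two are identical.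
- Against: insertion must beat aromatic cycloaddition and insertion at C4–H of the electron-rich ring. A diazo compound and an organolithium ring closure must be handled. About nine steps are needed to reach 9, against six.
- Comparison: both plans use the same temporary lactone and differ only in whether its C–O or its C–C bond is made last. The chosen plan is shorter and builds the skeleton in one annulation, so it is tried first and this alternative is kept as its fallback.

Alternative 3: The cut is the C2–C3 bond.
- Forward key step: the eight-membered cyclic enol ether A5 would be deprotonated at its benzylic OCH2 group by a chiral lithium amide base (LiNR2). The carbanion would attack the enol ether carbon across the ring in a [2,3]-Wittig shift. Ring B, the free C3 hydroxyl, the isopropenyl group and both stereocentres of A6 would appear together.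
- In favour: it is the only plan that makes a ring C–C bond and both stereocentres in one step, and it needs no oxidation at C3. In bond-forming efficiency of the key step it is the better of the two.
- Against: A5 is a medium ring with a Z-enol ether that is itself hard to close. Enantiotopic deprotonation by chiral amide bases is rarely fully selective, and the cis/trans outcome rests on a transannular transition state that cannot be predicted with confidence. [1,2]-Shift and β-elimination of the benzylic anion compete, and A6 again needs late allylic oxidation.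
- Comparison: in the chosen plan C2 is set by a catalyst and C3 follows from ring fusion, so stereocontrol is more secure. The overall length of this alternative is not lower, so it is the least attractive of the three.

Key step: step 6

Assumption: the ligand enantiomer in step 1 is the one that sends the phenoxide to the allyl face giving (2S); the sense is inferred from this catalyst class with simpler bromophenols.

## Route

Step 1
Reactants: 1 1-(5-bromo-2,4-dihydroxyphenyl)ethanone; 2 isoprene (2-methylbuta-1,3-diene)
Product: 3 1-[(2S)-6-hydroxy-2-(prop-1-en-2-yl)-2,3-dihydro-1-benzofuran-5-yl]ethanone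
Conditions: Pd2(dba)3 (cat.), TY-Phos-type chiral sulfinamide phosphine (cat., enantiomer giving 2S), NaOPh (1.3 equiv), 2 (5 equiv), toluene, 80 °C, sealed tube
Reagents that add atoms: none
Why: Asymmetric Heck/Tsuji–Trost heteroannulation of an ortho-bromophenol with a 1,3-diene: oxidative addition to zerovalent palladium, carbopalladation of the unsubstituted vinyl end of 2, then 5-exo attack of the ortho phenoxide on the π-allyl complex of divalent palladium. The chiral ligand decides which face of the allyl terminus is attacked and so sets C2 as S; the hydrogen-bonded second hydroxyl cannot reach the allyl unit.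

Step 2
Reactants: 3 1-[(2S)-6-hydroxy-2-(prop-1-en-2-yl)-2,3-dihydro-1-benzofuran-5-yl]ethanone
Product: 4 1-[(2S)-2-(prop-1-en-2-yl)-6-[(triisopropylsilyl)oxy]-2,3-dihydro-1-benzofuran-5-yl]ethanone
Conditions: TIPSOTf (1.2 equiv), 2,6-lutidine, CH2Cl2, 0 °C
Reagents that add atoms: triisopropylsilyl trifluoromethanesulfonate, CC(C)[Si](C(C)C)(C(C)C)OS(=O)(=O)C(F)(F)F
Why: Silylation of a hydrogen-bonded phenol needs the silyl triflate. The bulky group is chosen because it survives steps 3 to 9 and is not transferred from oxygen at the cation stage of step 6.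

Step 3
Reactants: 4 1-[(2S)-2-(prop-1-en-2-yl)-6-[(triisopropylsilyl)oxy]-2,3-dihydro-1-benzofuran-5-yl]ethanone
Product: 5 triisopropyl{[(2S)-5-(2-methyl-1,3-dioxolan-2-yl)-2-(prop-1-en-2-yl)-2,3-dihydro-1-benzofuran-6-yl]oxy}silane
Conditions: (TMSOCH2)2 (3 equiv), TMSOTf (10 mol %), CH2Cl2, −78 → −20 °C; pyridine quench
Reagents that add atoms: 1,2-bis(trimethylsilyloxy)ethane, C[Si](C)(C)OCCO[Si](C)(C)C
Why: Aprotic silyl-transfer ketalization is driven by formation of hexamethyldisiloxane and leaves the aryl silyl ether and the allylic aryl ether intact. The ketal removes the acceptor para to O1, which step 6 needs, and shields the ketone from the hydride of step 7.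

Step 4
Reactants: 5 triisopropyl{[(2S)-5-(2-methyl-1,3-dioxolan-2-yl)-2-(prop-1-en-2-yl)-2,3-dihydro-1-benzofuran-6-yl]oxy}silane
Product: 7 2-[(2S)-5-(2-methyl-1,3-dioxolan-2-yl)-6-[(triisopropylsilyl)oxy]-2,3-dihydro-1-benzofuran-2-yl]prop-2-enal, via allylic alcohol 6 (not isolated)
Conditions: SeO2 (0.3 equiv), t-BuOOH (3 equiv, in decane), CH2Cl2, 0 °C → rt; crude, then MnO2, CH2Cl2, rt
Reagents that add atoms: selenium dioxide, O=[Se]=O; tert-butyl hydroperoxide, CC(C)(C)OO
Why: Allylic oxidation by ene reaction and [2,3]-shift goes to the methyl group of a 1,1-disubstituted alkene in preference to the oxygen-bearing methine. MnO2 then converges alcohol 6 and any enal already formed on 7 without touching C2.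

Step 5
Reactants: 7 2-[(2S)-5-(2-methyl-1,3-dioxolan-2-yl)-6-[(triisopropylsilyl)oxy]-2,3-dihydro-1-benzofuran-2-yl]prop-2-enal
Product: 8 2-[(2S)-5-(2-methyl-1,3-dioxolan-2-yl)-6-[(triisopropylsilyl)oxy]-2,3-dihydro-1-benzofuran-2-yl]prop-2-enoic acid
Conditions: NaClO2, NaH2PO4, 2-methylbut-2-ene (excess), t-BuOH/H2O, 0 °C; used at once
Reagents that add atoms: sodium chlorite, [Na+].[O-]Cl=O
Why: Pinnick oxidation takes the enal to the acid under buffered conditions that do not epimerize C2. The alkene scavenger removes hypochlorous acid before it can chlorinate the electron-rich ring.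

Step 6
Reactants: 8 2-[(2S)-5-(2-methyl-1,3-dioxolan-2-yl)-6-[(triisopropylsilyl)oxy]-2,3-dihydro-1-benzofuran-2-yl]prop-2-enoic acid
Product: 9 (3aR,8bR)-7-(2-methyl-1,3-dioxolan-2-yl)-3-methylidene-6-[(triisopropylsilyl)oxy]-3a,8b-dihydrofuro[3,2-b][1]benzofuran-2(3H)-one
Conditions: DDQ (1.2 equiv), 2,6-dichloropyridine (2 equiv), 4 Å molecular sieves, ClCH2CH2Cl, 0 °C → rt
Reagents that add atoms: none
Why: Proposed new method: DDQ forms a charge-transfer complex with the electron-rich arene and removes hydride from C3, the only C–H bond whose cation is stabilized by both the para silyloxy oxygen and O1 (a 2,4-dioxygenated benzyl cation, at one limit an O-silylated para-quinone methide); the closest known reaction types are the DDQ-mediated oxidative benzylic lactonization of aryl-alkanoic acids and the 1,6-addition of carboxylic acids to para-quinone methides, neither shown on a dihydrobenzofuran that can aromatize. The carboxyl oxygen of the C2 acrylic acid then attacks the cationic C3 in a 5-exo-trig closure and the proton passes to the reduced quinone, giving the α-methylene-γ-lactone. Because the nucleophile is tethered to C2 it can reach C3 only from its own face, so the two five-membered rings are cis-fused and the new stereocentre (C8b of 9, C3 of the benzofuran) is set as R by the existing C2 centre. Site selectivity is electronic: C2–H lies next to an electron-poor alkene and is not activated, and the ketal in place of the acetyl group keeps the ring donor-rich. The selectivity that matters is capture against loss of the C2 proton to the benzofuran; the five-membered intramolecular closure, the absence of any base stronger than 2,6-dichloropyridine, the low temperature and the bulky silyl group that stays on oxygen are meant to secure it. Over-oxidation of 9 is slowed by the acyloxy group now on C3 and by using close to one equivalent of oxidant.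

Step 7
Reactants: 9 (3aR,8bR)-7-(2-methyl-1,3-dioxolan-2-yl)-3-methylidene-6-[(triisopropylsilyl)oxy]-3a,8b-dihydrofuro[3,2-b][1]benzofuran-2(3H)-one
Product: 10 (2R,3R)-2-(3-hydroxyprop-1-en-2-yl)-5-(2-methyl-1,3-dioxolan-2-yl)-6-[(triisopropylsilyl)oxy]-2,3-dihydro-1-benzofuran-3-ol
Conditions: i-Bu2AlH (4.5 equiv), CH2Cl2, −78 → 0 °C; aq. KNaC4H4O6
Reagents that add atoms: none
Why: i-Bu2AlH reduces the conjugated lactone in 1,2 fashion through the lactol to the primary allylic alcohol and frees the C3 hydroxyl. No bond to a stereocentre is broken, and the ketal keeps the ketone out of reach.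

Step 8
Reactants: 10 (2R,3R)-2-(3-hydroxyprop-1-en-2-yl)-5-(2-methyl-1,3-dioxolan-2-yl)-6-[(triisopropylsilyl)oxy]-2,3-dihydro-1-benzofuran-3-ol
Product: 11 2-[(2R,3R)-3-hydroxy-5-(2-methyl-1,3-dioxolan-2-yl)-6-[(triisopropylsilyl)oxy]-2,3-dihydro-1-benzofuran-2-yl]prop-2-en-1-yl acetate
Conditions: AcCl (1.1 equiv), 2,4,6-collidine, CH2Cl2, −78 °C
Reagents that add atoms: acetyl chloride, CC(=O)Cl
Why: Acylation at low temperature with a hindered pyridine base separates the primary allylic hydroxyl from the secondary benzylic one, which is shielded by the cis C2 chain.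

Step 9
Reactants: 11 2-[(2R,3R)-3-hydroxy-5-(2-methyl-1,3-dioxolan-2-yl)-6-[(triisopropylsilyl)oxy]-2,3-dihydro-1-benzofuran-2-yl]prop-2-en-1-yl acetate; 12 angelic acid [(2Z)-2-methylbut-2-enoic acid]
Product: 14 (2R,3R)-2-[3-(acetyloxy)prop-1-en-2-yl]-5-(2-methyl-1,3-dioxolan-2-yl)-6-[(triisopropylsilyl)oxy]-2,3-dihydro-1-benzofuran-3-yl (2Z)-2-methylbut-2-enoate, via mixed anhydride 13 (not isolated)
Conditions: 12, 2,4,6-Cl3C6H2COCl, Et3N, toluene, rt; filtered solution of 13 added to 11, THF, −78 °C; LiN(SiMe3)2 (1.05 equiv) dropwise, −78 → −40 °C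
Reagents that add atoms: none
Why: Yamaguchi-type mixed-anhydride acylation of the alkoxide, with no nucleophilic pyridine catalyst and no heating, avoids the addition–elimination path that turns angelates into tiglates and spares the ionizable benzylic ester. The alkoxide attacks the less hindered angeloyl carbonyl, and forming it in the presence of 13 leaves little time for acetyl migration.

Step 10
Reactants: 14 (2R,3R)-2-[3-(acetyloxy)prop-1-en-2-yl]-5-(2-methyl-1,3-dioxolan-2-yl)-6-[(triisopropylsilyl)oxy]-2,3-dihydro-1-benzofuran-3-yl (2Z)-2-methylbut-2-enoate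
Product: 16 (2R,3R)-5-acetyl-2-[3-(acetyloxy)prop-1-en-2-yl]-6-hydroxy-2,3-dihydro-1-benzofuran-3-yl (2Z)-2-methylbut-2-enoate, via silyl-protected ketone 15 (not isolated)
Conditions: PPTS (cat.), THF/H2O (4:1), rt; then Bu4NF, AcOH, 0 °C
Reagents that add atoms: water, O
Why: The aryl ketal, whose oxocarbenium ion is stabilized by the two ring oxygens, should hydrolyse far faster than the C3 ester ionizes, so the acetyl group is restored first. Buffered fluoride then cleaves the aryl silyl ether without forming a free para-phenoxide that could expel the angelate.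

## Compound list

1 | 1-(5-bromo-2,4-dihydroxyphenyl)ethanone | CC(=O)c1cc(Br)c(O)cc1O | starting material
2 | isoprene (2-methylbuta-1,3-diene) | C=CC(C)=C | starting material
3 | 1-[(2S)-6-hydroxy-2-(prop-1-en-2-yl)-2,3-dihydro-1-benzofuran-5-yl]ethanone | C=C(C)[C@@H]1Cc2cc(C(C)=O)c(O)cc2O1 | intermediate
4 | 1-[(2S)-2-(prop-1-en-2-yl)-6-[(triisopropylsilyl)oxy]-2,3-dihydro-1-benzofuran-5-yl]ethanone | C=C(C)[C@@H]1Cc2cc(C(C)=O)c(O[Si](C(C)C)(C(C)C)C(C)C)cc2O1 | intermediate
5 | triisopropyl{[(2S)-5-(2-methyl-1,3-dioxolan-2-yl)-2-(prop-1-en-2-yl)-2,3-dihydro-1-benzofuran-6-yl]oxy}silane | C=C(C)[C@@H]1Cc2cc(C3(C)OCCO3)c(O[Si](C(C)C)(C(C)C)C(C)C)cc2O1 | intermediate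
6 | 2-[(2S)-5-(2-methyl-1,3-dioxolan-2-yl)-6-[(triisopropylsilyl)oxy]-2,3-dihydro-1-benzofuran-2-yl]prop-2-en-1-ol | C=C(CO)[C@@H]1Cc2cc(C3(C)OCCO3)c(O[Si](C(C)C)(C(C)C)C(C)C)cc2O1 | intermediate (not isolated)
7 | 2-[(2S)-5-(2-methyl-1,3-dioxolan-2-yl)-6-[(triisopropylsilyl)oxy]-2,3-dihydro-1-benzofuran-2-yl]prop-2-enal | C=C(C=O)[C@@H]1Cc2cc(C3(C)OCCO3)c(O[Si](C(C)C)(C(C)C)C(C)C)cc2O1 | intermediate
8 | 2-[(2S)-5-(2-methyl-1,3-dioxolan-2-yl)-6-[(triisopropylsilyl)oxy]-2,3-dihydro-1-benzofuran-2-yl]prop-2-enoic acid | C=C(C(=O)O)[C@@H]1Cc2cc(C3(C)OCCO3)c(O[Si](C(C)C)(C(C)C)C(C)C)cc2O1 | intermediate (key-step precursor)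
9 | (3aR,8bR)-7-(2-methyl-1,3-dioxolan-2-yl)-3-methylidene-6-[(triisopropylsilyl)oxy]-3a,8b-dihydrofuro[3,2-b][1]benzofuran-2(3H)-one | C=C1C(=O)O[C@@H]2c3cc(C4(C)OCCO4)c(O[Si](C(C)C)(C(C)C)C(C)C)cc3O[C@H]12 | intermediate (key-step product)
10 | (2R,3R)-2-(3-hydroxyprop-1-en-2-yl)-5-(2-methyl-1,3-dioxolan-2-yl)-6-[(triisopropylsilyl)oxy]-2,3-dihydro-1-benzofuran-3-ol | C=C(CO)[C@H]1Oc2cc(O[Si](C(C)C)(C(C)C)C(C)C)c(C3(C)OCCO3)cc2[C@H]1O | intermediate
11 | 2-[(2R,3R)-3-hydroxy-5-(2-methyl-1,3-dioxolan-2-yl)-6-[(triisopropylsilyl)oxy]-2,3-dihydro-1-benzofuran-2-yl]prop-2-en-1-yl acetate | C=C(COC(C)=O)[C@H]1Oc2cc(O[Si](C(C)C)(C(C)C)C(C)C)c(C3(C)OCCO3)cc2[C@H]1O | intermediate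
12 | angelic acid, (2Z)-2-methylbut-2-enoic acid | C/C=C(/C)C(=O)O | starting material
13 | (2Z)-2-methylbut-2-enoic 2,4,6-trichlorobenzoic anhydride | C/C=C(/C)C(=O)OC(=O)c1c(Cl)cc(Cl)cc1Cl | intermediate (not isolated)
14 | (2R,3R)-2-[3-(acetyloxy)prop-1-en-2-yl]-5-(2-methyl-1,3-dioxolan-2-yl)-6-[(triisopropylsilyl)oxy]-2,3-dihydro-1-benzofuran-3-yl (2Z)-2-methylbut-2-enoate | C=C(COC(C)=O)[C@H]1Oc2cc(O[Si](C(C)C)(C(C)C)C(C)C)c(C3(C)OCCO3)cc2[C@H]1OC(=O)/C(C)=C\C | intermediate
15 | (2R,3R)-5-acetyl-2-[3-(acetyloxy)prop-1-en-2-yl]-6-[(triisopropylsilyl)oxy]-2,3-dihydro-1-benzofuran-3-yl (2Z)-2-methylbut-2-enoate | C=C(COC(C)=O)[C@H]1Oc2cc(O[Si](C(C)C)(C(C)C)C(C)C)c(C(C)=O)cc2[C@H]1OC(=O)/C(C)=C\C | intermediate (not isolated)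
16 | (2R,3R)-5-acetyl-2-[3-(acetyloxy)prop-1-en-2-yl]-6-hydroxy-2,3-dihydro-1-benzofuran-3-yl (2Z)-2-methylbut-2-enoate | C=C(COC(C)=O)[C@H]1Oc2cc(O)c(C(C)=O)cc2[C@H]1OC(=O)/C(C)=C\C | target

Total step count: 10. Longest linear sequence: 10 steps (1 to 16).

## Least certain steps

Step 6 (key step). The most likely failure is loss of the C2 proton from the benzylic cation, giving the aromatic benzofuran faster than the carboxyl group closes the lactone. The reduced quinone anion sits in the ion pair as a base, and the aromatic product is a thermodynamic sink. Re-ionization of the product lactone by the acidic hydroquinone would lead to the same sink.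

The fallback sets out from 1 and returns at 9; it makes the C3–O bond by carbonyl reduction and the C2–C bond by carbene insertion, so no benzylic cation occurs. 1 would be alkylated on its free para-hydroxyl with 2-bromo-N-methoxy-N-methylacetamide (K2CO3, acetone) to give 2-(4-acetyl-2-bromo-5-hydroxyphenoxy)-N-methoxy-N-methylacetamide F1. Silylation as in step 2 would give 2-{4-acetyl-2-bromo-5-[(triisopropylsilyl)oxy]phenoxy}-N-methoxy-N-methylacetamide F2, and ketalization as in step 3 the dioxolane 2-{2-bromo-4-(2-methyl-1,3-dioxolan-2-yl)-5-[(triisopropylsilyl)oxy]phenoxy}-N-methoxy-N-methylacetamide F3. Bromine–lithium exchange (n-BuLi, THF, −100 °C) with Parham cyclization onto the amide should give 5-(2-methyl-1,3-dioxolan-2-yl)-6-[(triisopropylsilyl)oxy]-1-benzofuran-3(2H)-one F4. CBS reduction ((R)-Me-CBS, BH3·SMe2, on the usual large-aryl/small-methylene model) should give (3R)-5-(2-methyl-1,3-dioxolan-2-yl)-6-[(triisopropylsilyl)oxy]-2,3-dihydro-1-benzofuran-3-ol F5. Coupling with (diethoxyphosphoryl)acetic acid (N,N'-dicyclohexylcarbodiimide, DMAP) would give the (3R)-benzofuran-3-yl (diethoxyphosphoryl)acetate F6, and diazo transfer (4-acetamidobenzenesulfonyl azide, DBU, MeCN) the (3R)-benzofuran-3-yl diazo(diethoxyphosphoryl)acetate F7, the same compound as A3. Rh2(OAc)4 (cat.) in CH2Cl2 should induce 1,5 C–H insertion at C2 next to O1 to give the cis-fused phosphono lactone, diethyl [(8bR)-7-(2-methyl-1,3-dioxolan-2-yl)-2-oxo-6-[(triisopropylsilyl)oxy]-3,3a-dihydro-2H,8bH-furo[3,2-b][1]benzofuran-3-yl]phosphonate F8, as a mixture at the phosphorus-bearing carbon. Horner–Wadsworth–Emmons methylenation (aq. formaldehyde, K2CO3, THF) would give 9.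

Step 1. The most likely failure is incomplete enantio- or regiocontrol, or stalled oxidative addition. The bromide is electron-rich and doubly hydroxylated, its hydrogen-bonded hydroxy ketone can bind metal or base and loosen the chiral pocket, and insertion at the substituted end of the diene would give the 2-methyl-2-vinyl isomer.

The fallback sets out from 1 and returns at 4; it sets C2 by reagent-controlled epoxidation and an SN2 ring closure. Stille coupling of 1 with tributyl(3-methylbut-2-en-1-yl)stannane (Pd(PPh3)4, DMF, 90 °C) would give 1-[2,4-dihydroxy-5-(3-methylbut-2-en-1-yl)phenyl]ethanone F9. Ac2O/pyridine would give 4-acetyl-6-(3-methylbut-2-en-1-yl)-1,3-phenylene diacetate F10. Shi epoxidation (D-fructose-derived ketone, KHSO5, K2CO3, MeCN/dimethoxymethane/H2O, 0 °C; the enantiomeric ketone if the sense is opposite) would give 4-acetyl-6-{[(2R)-3,3-dimethyloxiran-2-yl]methyl}-1,3-phenylene diacetate F11. K2CO3 in MeOH removes the acetates, and the phenoxide next to the chain opens the epoxide at the secondary carbon (5-exo-tet, inversion) to give 1-[(2S)-6-hydroxy-2-(2-hydroxypropan-2-yl)-2,3-dihydro-1-benzofuran-5-yl]ethanone F12. Silylation as in step 2 would give 1-[(2S)-2-(2-hydroxypropan-2-yl)-6-[(triisopropylsilyl)oxy]-2,3-dihydro-1-benzofuran-5-yl]ethanone F13, and dehydration with the Burgess reagent (benzene, 50 °C) would give 4.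

Step 4. The most likely failure is loss of site selectivity or over-oxidation: ene attack at the oxygen-bearing C2 methine, ketal hydrolysis by selenous acid, or oxidation of the benzylic methylene.

The fallback sets out from 5 and returns at 8; it builds the acid carbon by carbonylation and not by C–H oxidation. Oxidative cleavage of the alkene (OsO4 cat., NaIO4, 2,6-lutidine, dioxane/H2O) would give 1-[(2S)-5-(2-methyl-1,3-dioxolan-2-yl)-6-[(triisopropylsilyl)oxy]-2,3-dihydro-1-benzofuran-2-yl]ethanone F14. Kinetic enolization toward the methyl group (KN(SiMe3)2, PhNTf2, THF, −78 °C) would give 1-[(2S)-5-(2-methyl-1,3-dioxolan-2-yl)-6-[(triisopropylsilyl)oxy]-2,3-dihydro-1-benzofuran-2-yl]ethenyl trifluoromethanesulfonate F15. Palladium-catalysed hydroxycarbonylation (Pd(OAc)2, PPh3, CO 1 atm, KOAc, DMF/H2O) would give 8.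

Step 9. The most likely failure is Z-to-E isomerization of the angeloyl unit, or acetyl migration from the primary oxygen to the C3 alkoxide through a seven-membered transition state before acylation.

The fallback sets out from 11 and returns at 14; it builds the Z-alkene on the ester and does not carry it. Coupling of 11 with 2-[bis(2,2,2-trifluoroethoxy)phosphoryl]propanoic acid (N,N'-dicyclohexylcarbodiimide, DMAP, CH2Cl2, 0 °C) would give (2R,3R)-2-[3-(acetyloxy)prop-1-en-2-yl]-5-(2-methyl-1,3-dioxolan-2-yl)-6-[(triisopropylsilyl)oxy]-2,3-dihydro-1-benzofuran-3-yl 2-[bis(2,2,2-trifluoroethoxy)phosphoryl]propanoate F16. Still–Gennari olefination with acetaldehyde (KN(SiMe3)2, 18-crown-6, THF, −78 °C) would give 14.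

## Further compounds

F1 | step 6 | 2-(4-acetyl-2-bromo-5-hydroxyphenoxy)-N-methoxy-N-methylacetamide | CON(C)C(=O)COc1cc(O)c(C(C)=O)cc1Br
F2 | step 6 | 2-{4-acetyl-2-bromo-5-[(triisopropylsilyl)oxy]phenoxy}-N-methoxy-N-methylacetamide | CON(C)C(=O)COc1cc(O[Si](C(C)C)(C(C)C)C(C)C)c(C(C)=O)cc1Br
F3 | step 6 | 2-{2-bromo-4-(2-methyl-1,3-dioxolan-2-yl)-5-[(triisopropylsilyl)oxy]phenoxy}-N-methoxy-N-methylacetamide | CON(C)C(=O)COc1cc(O[Si](C(C)C)(C(C)C)C(C)C)c(C2(C)OCCO2)cc1Br
F4 | step 6 | 5-(2-methyl-1,3-dioxolan-2-yl)-6-[(triisopropylsilyl)oxy]-1-benzofuran-3(2H)-one | O=C1COc2cc(O[Si](C(C)C)(C(C)C)C(C)C)c(C3(C)OCCO3)cc21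
F5 | step 6 | (3R)-5-(2-methyl-1,3-dioxolan-2-yl)-6-[(triisopropylsilyl)oxy]-2,3-dihydro-1-benzofuran-3-ol | O[C@H]1COc2cc(O[Si](C(C)C)(C(C)C)C(C)C)c(C3(C)OCCO3)cc21
F6 | step 6 | (3R)-5-(2-methyl-1,3-dioxolan-2-yl)-6-[(triisopropylsilyl)oxy]-2,3-dihydro-1-benzofuran-3-yl (diethoxyphosphoryl)acetate | CCOP(=O)(OCC)CC(=O)O[C@H]1COc2cc(O[Si](C(C)C)(C(C)C)C(C)C)c(C3(C)OCCO3)cc21
F7 | step 6 | (3R)-5-(2-methyl-1,3-dioxolan-2-yl)-6-[(triisopropylsilyl)oxy]-2,3-dihydro-1-benzofuran-3-yl diazo(diethoxyphosphoryl)acetate | CCOP(=O)(OCC)C(=[N+]=[N-])C(=O)O[C@H]1COc2cc(O[Si](C(C)C)(C(C)C)C(C)C)c(C3(C)OCCO3)cc21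
F8 | step 6 | diethyl [(8bR)-7-(2-methyl-1,3-dioxolan-2-yl)-2-oxo-6-[(triisopropylsilyl)oxy]-3,3a-dihydro-2H,8bH-furo[3,2-b][1]benzofuran-3-yl]phosphonate, cis-fused, mixture at C3 | CCOP(=O)(OCC)C1C(=O)O[C@@H]2c3cc(C4(C)OCCO4)c(O[Si](C(C)C)(C(C)C)C(C)C)cc3O[C@H]12
F9 | step 1 | 1-[2,4-dihydroxy-5-(3-methylbut-2-en-1-yl)phenyl]ethanone | CC(C)=CCc1cc(C(C)=O)c(O)cc1O
F10 | step 1 | 4-acetyl-6-(3-methylbut-2-en-1-yl)-1,3-phenylene diacetate | CC(C)=CCc1cc(C(C)=O)c(OC(C)=O)cc1OC(C)=O
F11 | step 1 | 4-acetyl-6-{[(2R)-3,3-dimethyloxiran-2-yl]methyl}-1,3-phenylene diacetate | CC(=O)Oc1cc(OC(C)=O)c(C(C)=O)cc1C[C@H]1OC1(C)C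
F12 | step 1 | 1-[(2S)-6-hydroxy-2-(2-hydroxypropan-2-yl)-2,3-dihydro-1-benzofuran-5-yl]ethanone | CC(C)(O)[C@@H]1Cc2cc(C(C)=O)c(O)cc2O1
F13 | step 1 | 1-[(2S)-2-(2-hydroxypropan-2-yl)-6-[(triisopropylsilyl)oxy]-2,3-dihydro-1-benzofuran-5-yl]ethanone | CC(C)(O)[C@@H]1Cc2cc(C(C)=O)c(O[Si](C(C)C)(C(C)C)C(C)C)cc2O1
F14 | step 4 | 1-[(2S)-5-(2-methyl-1,3-dioxolan-2-yl)-6-[(triisopropylsilyl)oxy]-2,3-dihydro-1-benzofuran-2-yl]ethanone | CC(=O)[C@@H]1Cc2cc(C3(C)OCCO3)c(O[Si](C(C)C)(C(C)C)C(C)C)cc2O1
F15 | step 4 | 1-[(2S)-5-(2-methyl-1,3-dioxolan-2-yl)-6-[(triisopropylsilyl)oxy]-2,3-dihydro-1-benzofuran-2-yl]ethenyl trifluoromethanesulfonate | C=C(OS(=O)(=O)C(F)(F)F)[C@@H]1Cc2cc(C3(C)OCCO3)c(O[Si](C(C)C)(C(C)C)C(C)C)cc2O1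
F16 | step 9 | (2R,3R)-2-[3-(acetyloxy)prop-1-en-2-yl]-5-(2-methyl-1,3-dioxolan-2-yl)-6-[(triisopropylsilyl)oxy]-2,3-dihydro-1-benzofuran-3-yl 2-[bis(2,2,2-trifluoroethoxy)phosphoryl]propanoate | C=C(COC(C)=O)[C@H]1Oc2cc(O[Si](C(C)C)(C(C)C)C(C)C)c(C3(C)OCCO3)cc2[C@H]1OC(=O)C(C)P(=O)(OCC(F)(F)F)OCC(F)(F)F
A1 | alternative 1 | (3R,4R)-6-acetyl-7-[(tert-butyldimethylsilyl)oxy]-3-hydroxy-2,2-dimethyl-3,4-dihydro-2H-chromen-4-yl (2Z)-2-methylbut-2-enoate | C/C=C(/C)C(=O)O[C@@H]1c2cc(C(C)=O)c(O[Si](C)(C)C(C)(C)C)cc2OC(C)(C)[C@@H]1O
A2 | alternative 1 | (2R,3R)-5-acetyl-6-[(tert-butyldimethylsilyl)oxy]-2-(prop-1-en-2-yl)-2,3-dihydro-1-benzofuran-3-yl (2Z)-2-methylbut-2-enoate | C=C(C)[C@H]1Oc2cc(O[Si](C)(C)C(C)(C)C)c(C(C)=O)cc2[C@H]1OC(=O)/C(C)=C\C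
A3 | alternative 2 | (3R)-5-(2-methyl-1,3-dioxolan-2-yl)-6-[(triisopropylsilyl)oxy]-2,3-dihydro-1-benzofuran-3-yl diazo(diethoxyphosphoryl)acetate | CCOP(=O)(OCC)C(=[N+]=[N-])C(=O)O[C@H]1COc2cc(O[Si](C(C)C)(C(C)C)C(C)C)c(C3(C)OCCO3)cc21
A4 | alternative 2 | diethyl [cis-fused (8bR)-7-(2-methyl-1,3-dioxolan-2-yl)-2-oxo-6-[(triisopropylsilyl)oxy]-3,3a-dihydro-2H,8bH-furo[3,2-b][1]benzofuran-3-yl]phosphonate | CCOP(=O)(OCC)[C@H]1C(=O)O[C@@H]2c3cc(C4(C)OCCO4)c(O[Si](C(C)C)(C(C)C)C(C)C)cc3O[C@H]12
A5 | alternative 3 | 3-methyl-8-(2-methyl-1,3-dioxolan-2-yl)-9-[(triisopropylsilyl)oxy]-4H,6H-1,5-benzodioxocine | CC1=COc2cc(O[Si](C(C)C)(C(C)C)C(C)C)c(C3(C)OCCO3)cc2COC1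
A6 | alternative 3 | (2R,3R)-5-(2-methyl-1,3-dioxolan-2-yl)-2-(prop-1-en-2-yl)-6-[(triisopropylsilyl)oxy]-2,3-dihydro-1-benzofuran-3-ol | C=C(C)[C@H]1Oc2cc(O[Si](C(C)C)(C(C)C)C(C)C)c(C3(C)OCCO3)cc2[C@H]1O
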